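**On the bench.** Birch, made at your flask's strength, gains target more slowly than maple: 0.0575 h⁻¹ from 1.33 h to 3.00 h, against 0.141 h⁻¹ from 1.50 h to 3.00 h, both as fractions of the charge. Your partner is in the flask, and starting material goes in steadily until 2.5 h.

| flask | starting material | partner | remark | time |
|---|---|---|---|---|
| maple | 1.1 M (fed, over 2.5 h) | 0.95 equiv | run made earlier |  |
| oak | 1.8 M (fed, over 2.5 h) | 0.95 equiv | run made earlier |  |
| birch | 0.80 M (fed, over 2.5 h) | 0.47 equiv | run made earlier |  |
| flask | 0.80 M (fed, over 2.5 h) | 0.950 equiv |  | 3.0 h |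

| run | time / h | target / % | starting material / % |
|---|---|---|---|
| maple | 0.500 | 0 | 12.0 |
| maple | 1.00 | 2.6 | 24.6 |
| maple | 1.50 | 7.7 | 33.9 |
| maple | 2.00 | 14.6 | 39.7 |
| maple | 2.50 | 22.2 | 45.2 |
| maple | 3.00 | 28.9 | 36.5 |
| maple | 4.00 | 35.3 | 26.5 |
| oak | 0.200 | 0 | 5.6 |
| oak | 0.500 | 0.1 | 11.9 |
| oak | 1.00 | 4.6 | 23.5 |
| oak | 1.50 | 10.6 | 30.2 |
| oak | 2.00 | 19.3 | 35.1 |
| oak | 3.00 | 31.1 | 29.8 |
| oak | 4.00 | 35.3 | 18.2 |
| birch | 0.667 | 0.7 | 17.3 |
| birch | 1.33 | 3.2 | 32.5 |
| birch | 2.00 | 6.3 | 46.4 |
| birch | 3.00 | 12.8 | 51.5 |
| birch | 4.00 | 17.9 | 44.0 |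

(readings scatter by 0.5 percentage points)

- in percentages every species weighs as the starting material in it: one homo product or side product counts as two
- the analysis behind the earlier runs scatters by 0.5 percentage points, standard deviation
- reactions considered so far: starting material <-> open intermediate; partner -> second intermediate; open intermediate + second intermediate -> target; 2 open intermediate -> homo product; starting material + target -> side product
- percentages count the whole charge, also what has not yet gone in

* amount of target in percent of the starting material charged, at 40 min, 1.5 h and 3.0 h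

**What to expect.** Target needs second intermediate, which comes from partner, so I take the straight line through birch's bending curve and scale it by the partner charged. This is the partner-scaled climb, the mean gain of target per hour multiplied by the ratio of partner charges: 0.116 h⁻¹. From 1.5 h to 3.0 h I therefore expect a gain of 17 percentage points, and the scatter of two readings carries 1.3 points into it.

**Leave alone.** Keep the partner at 0.950 equiv: birch, with 0.47 equiv, read 12.8% at 3.00 h.

**The forecast.** It gives 0.8%, 6.5% and 24.5%, a gain of 18 points between the last two. Its ground: "Birch has the right concentration but half the partner".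

    starting material ⇌ open intermediate (K = 0.560, k = 0.00360 s⁻¹)
    partner → second intermediate (k = 9.49 × 10⁻⁵ s⁻¹)
    open intermediate + second intermediate → target (k = 6.67 × 10⁻⁴ M⁻¹ s⁻¹)
    2 open intermediate → homo product (k = 3.46 × 10⁻⁵ M⁻¹ s⁻¹)
    starting material + target → side product (k = 1.16 × 10⁻⁴ M⁻¹ s⁻¹)

**The result.** The flask gives 0.722%, 6.40% and 25.2%, and at 3.00 h it also holds 7.48% side product. Its gain from 1.5 h to 3.0 h is 19 points, a climb of 0.125 h⁻¹ against the scaled 0.116 h⁻¹, so my gain falls 1.4 points short. Oak has 0.95 equiv of partner, as your flask has, but a charge of 1.8 M against your 0.80 M; the scaled climb gives it 17 points from 1.50 h to 3.00 h, where its readings show 20 points.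

The runs were generated by integration for substances that don't exist; noise was put on by code.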